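## Retrosynthetic overview

1. Both cinnamate esters are cut last. The p-coumarate sits on the C9 oxygen and the ferulate on the propanol oxygen. Cutting them leads back to a differentiated diol with C9–OH free, the propanol as its TBS ether and the guaiacyl phenol as its TIPS ether.
2. C9–OH comes from a trans methyl ester on C3 of the 2,3-dihydrobenzofuran.
3. The plan rests on one feature: C2 and C3 of the dihydrofuran ring are the two carbons of the C2=C3 bond of an intact 5,7-disubstituted benzofuran. The guaiacyl ring (C2–C1') and the one-carbon unit C9 (C3–C9) are added across that bond with aryl–Pd, CO and MeOH.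
4. Ring order: the benzene ring is bought with its propanol chain. The furan ring is closed early by Sonogashira coupling and 5-endo-dig annulation of an o-iodophenol. No ring is formed afterwards, because the key step only saturates the furan ring.

Key step: step 6

Assumption: the sense of induction of the chiral bisphosphine in step 6 cannot be predicted, so the (R)-ligand is written and its equally available antipode is used instead if a first run shows that it leads to 2R; C9 denotes the carbon on C3 and C1' the guaiacyl ipso carbon.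

## Route

Step 1
Reactants: 1 4-(3-hydroxypropyl)-2-methoxyphenol (dihydroconiferyl alcohol)
Product: 2 4-(3-hydroxypropyl)-2-iodo-6-methoxyphenol
Conditions: I2 (1.05 equiv), KI, NaHCO3 (1.5 equiv), THF–H2O, 0 °C → rt
Reagents that add atoms: iodine, II
Why: Electrophilic aromatic iodination with molecular iodine, which attacks only a phenol(ate)-activated carbon, should go to the single free position ortho to the OH (the para position carries the chain), as in the iodination of vanillin to 5-iodovanillin.

Step 2
Reactants: 2 4-(3-hydroxypropyl)-2-iodo-6-methoxyphenol; 3 trimethylsilylacetylene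
Product: 5 3-[7-methoxy-2-(trimethylsilyl)-1-benzofuran-5-yl]propan-1-ol, via alkynylphenol 4 (not isolated)
Conditions: PdCl2(PPh3)2 (3 mol %), CuI (6 mol %), Et3N, DMF, sealed tube, rt then 80 °C
Reagents that add atoms: none
Why: Sonogashira coupling of the o-iodophenol, followed on heating by metal-promoted 5-endo-dig addition of the phenol O–H to the alkyne, is the standard heteroannulation to 2-silylbenzofurans and tolerates free hydroxyl groups.

Step 3
Reactants: 5 3-[7-methoxy-2-(trimethylsilyl)-1-benzofuran-5-yl]propan-1-ol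
Product: 6 3-(7-methoxy-1-benzofuran-5-yl)propan-1-ol
Conditions: TBAF·3H2O (1.2 equiv), THF, rt
Reagents that add atoms: none
Why: Fluoride-induced protodesilylation of a 2-silyl heteroarene, in which fluoride attacks silicon and the stabilised C2 benzofuranyl carbanion equivalent is protonated by water.

Step 4
Reactants: 6 3-(7-methoxy-1-benzofuran-5-yl)propan-1-ol
Product: 7 tert-butyl[3-(7-methoxy-1-benzofuran-5-yl)propoxy]dimethylsilane
Conditions: TBSCl (1.2 equiv), imidazole (2.5 equiv), CH2Cl2, 0 °C → rt
Reagents that add atoms: tert-butyldimethylsilyl chloride, CC(C)(C)[Si](C)(C)Cl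
Why: Imidazole-promoted silylation of the only hydroxyl group left, placed after ring closure so that no phenol competes.

Step 5
Reactants: 8 4-iodo-2-methoxyphenol
Product: 9 (4-iodo-2-methoxyphenoxy)triisopropylsilane
Conditions: TIPSCl (1.2 equiv), imidazole (2.5 equiv), DMF, rt
Reagents that add atoms: triisopropylsilyl chloride, CC(C)[Si](Cl)(C(C)C)C(C)C
Why: Standard phenol silylation; TIPS is chosen because aryl TIPS ethers withstand amine bases and dilute acid yet fall to fluoride at the end.

Step 6
Reactants: 7 tert-butyl[3-(7-methoxy-1-benzofuran-5-yl)propoxy]dimethylsilane; 9 (4-iodo-2-methoxyphenoxy)triisopropylsilane; 10 carbon monoxide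
Product: 12 methyl (2R,3R)-5-[3-(tert-butyldimethylsilyloxy)propyl]-7-methoxy-2-[3-methoxy-4-(triisopropylsilyloxy)phenyl]-2,3-dihydro-1-benzofuran-3-carboxylate (trans), via cis ester 11 (not isolated)
Conditions: Pd2(dba)3·CHCl3 (5 mol %), (R)-SEGPHOS (12 mol %), 9 (2 equiv), AgOTf (2.2 equiv), 1,2,2,6,6-pentamethylpiperidine (3 equiv), CO (1 atm), MeOH (5 equiv), PhMe, 60 °C; then vent, Celite, aq. NaHCO3 wash, PhMe, DBU (0.5 equiv), 40 °C
Reagents that add atoms: methanol, CO
Why: Proposed new method: oxidative addition of 9 to the Pd(0)–bisphosphine and removal of iodide by AgOTf should give a cationic aryl–Pd(II) that binds the C2=C3 enol-ether bond of 7 and inserts it syn, aryl to C2 and Pd to C3 (held as an η3-benzyl); because H2 then lies on the ring face opposite to Pd, syn β-hydride elimination is not available, and CO insertion with retention followed by methanolysis of the acyl–Pd should give cis ester 11 and return Pd(0). The closest known reaction types are intramolecular dearomative Heck/anion-capture cascades of indoles and benzofurans, domino Heck/alkoxycarbonylation of tethered alkenes, cationic asymmetric Heck arylation of 2,3-dihydrofuran at C2 and Heck-type C2 arylation of benzofurans; the intermolecular, enantioselective three-component version on a benzofuran has not been shown. No ring is closed: only the C2–C1' and C3–C9 bonds are made on the existing furan ring, which loses its aromaticity. C2 is set in the migratory insertion, where the C2-symmetric bisphosphine leaves only two diagonal quadrants open for the flat benzo-fused substrate and so selects one face of C2=C3; C3 is first cis to the aryl group as a result of syn addition and retentive carbonylation and is then inverted by DBU through the ester enolate to the more stable trans (2R,3R) arrangement, C2 staying intact because loss of the ring aryloxide from that enolate would be the reverse of a disfavoured 5-endo-trig closure. Regioselectivity rests on the polarity of the enol ether (C2 electrophilic, C3 nucleophilic towards Pd) and on benzylic stabilisation of the C3–Pd bond. Chemoselectivity requires carbopalladation to come before carbonylation: CO insertion into aryl–Pd is reversible at 1 atm and only methanolysis is final, so low CO pressure, little MeOH and an excess of the cheap 9 are used, while a hindered amine in place of carboxylate or carbonate closes the concerted-metalation route to the 2-arylbenzofuran and keeps the TBS ether safe from acid.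

Step 7
Reactants: 12 methyl (2R,3R)-trans ester
Product: 13 {(2R,3S)-5-[3-(tert-butyldimethylsilyloxy)propyl]-7-methoxy-2-[3-methoxy-4-(triisopropylsilyloxy)phenyl]-2,3-dihydro-1-benzofuran-3-yl}methanol
Conditions: DIBAL-H (3 equiv), CH2Cl2, −78 → 0 °C; aq. Rochelle salt
Reagents that add atoms: none
Why: DIBAL-H reduction of the ester to the primary alcohol leaves both silyl ethers alone, and C3 cannot drift at the transient aldehyde because it already holds the more stable trans arrangement (the descriptor changes to 3S only through CIP priorities).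

Step 8
Reactants: 14 (E)-p-coumaric acid
Product: 16 (E)-3-[4-(triisopropylsilyloxy)phenyl]acrylic acid, via bis-silyl coumarate 15 (not isolated)
Conditions: TIPSCl (2.3 equiv), imidazole (5 equiv), DMF, rt; then AcOH–THF–H2O (3:1:1), 40 °C
Reagents that add atoms: triisopropylsilyl chloride, CC(C)[Si](Cl)(C(C)C)C(C)C
Why: Exhaustive silylation followed by selective hydrolysis, in which the silyl ester is cleaved by aqueous acetic acid while the aryl TIPS ether is inert to it.

Step 9
Reactants: 13 C9 alcohol; 16 (E)-3-[4-(triisopropylsilyloxy)phenyl]acrylic acid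
Product: 17 {(2R,3S)-5-[3-(tert-butyldimethylsilyloxy)propyl]-7-methoxy-2-[3-methoxy-4-(triisopropylsilyloxy)phenyl]-2,3-dihydro-1-benzofuran-3-yl}methyl (E)-3-[4-(triisopropylsilyloxy)phenyl]acrylate
Conditions: DCC (1.3 equiv), DMAP (0.2 equiv), CH2Cl2, 0 °C → rt
Reagents that add atoms: none
Why: Steglich esterification of the only free hydroxyl group under neutral conditions that touch neither stereocentre nor the E-alkene.

Step 10
Reactants: 17 C9 coumarate with the TBS ether in place
Product: 18 {(2R,3S)-5-(3-hydroxypropyl)-7-methoxy-2-[3-methoxy-4-(triisopropylsilyloxy)phenyl]-2,3-dihydro-1-benzofuran-3-yl}methyl (E)-3-[4-(triisopropylsilyloxy)phenyl]acrylate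
Conditions: CSA (10 mol %), MeOH–CH2Cl2 (1:1), 0 °C
Reagents that add atoms: none
Why: Acid-catalysed methanolysis of silyl ethers cleaves a primary alkyl TBS ether far faster than aryl TIPS ethers, and catalytic acid at 0 °C should not transesterify the conjugated ester.

Step 11
Reactants: 19 (E)-ferulic acid
Product: 21 (E)-3-[3-methoxy-4-(triisopropylsilyloxy)phenyl]acrylic acid, via bis-silyl ferulate 20 (not isolated)
Conditions: TIPSCl (2.3 equiv), imidazole (5 equiv), DMF, rt; then AcOH–THF–H2O (3:1:1), 40 °C
Reagents that add atoms: triisopropylsilyl chloride, CC(C)[Si](Cl)(C(C)C)C(C)C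
Why: The same exhaustive silylation and selective silyl ester hydrolysis as in step 8.

Step 12
Reactants: 18 free propanol; 21 (E)-3-[3-methoxy-4-(triisopropylsilyloxy)phenyl]acrylic acid
Product: 22 tris-O-TIPS boehmenan X (18 acylated on the propanol oxygen by 21; 2R,3S; both alkenes E)
Conditions: DCC (1.3 equiv), DMAP (0.2 equiv), CH2Cl2, 0 °C → rt
Reagents that add atoms: none
Why: Steglich esterification of an unhindered primary alcohol, with all three phenols masked so that only one acylation site exists.

Step 13
Reactants: 22 tris-O-TIPS boehmenan X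
Product: 23 (+)-boehmenan X
Conditions: TBAF (3.5 equiv), AcOH (3.5 equiv), THF, 0 °C
Reagents that add atoms: none
Why: Fluoride desilylation removes aryl silyl ethers rapidly, and the acetic acid buffer protonates each phenoxide at once, so neither ester cleavage nor opening of the C2–O bond through a p-quinone methide (which would scramble C2) should occur.

## Compound list

1 | 4-(3-hydroxypropyl)-2-methoxyphenol (dihydroconiferyl alcohol) | COc1cc(CCCO)ccc1O | starting material
2 | 4-(3-hydroxypropyl)-2-iodo-6-methoxyphenol | COc1cc(CCCO)cc(I)c1O | intermediate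
3 | trimethylsilylacetylene | C#C[Si](C)(C)C | starting material
4 | 4-(3-hydroxypropyl)-2-methoxy-6-[(trimethylsilyl)ethynyl]phenol | COc1cc(CCCO)cc(C#C[Si](C)(C)C)c1O | intermediate
5 | 3-[7-methoxy-2-(trimethylsilyl)-1-benzofuran-5-yl]propan-1-ol | COc1cc(CCCO)cc2cc([Si](C)(C)C)oc12 | intermediate
6 | 3-(7-methoxy-1-benzofuran-5-yl)propan-1-ol | COc1cc(CCCO)cc2ccoc12 | intermediate
7 | tert-butyl[3-(7-methoxy-1-benzofuran-5-yl)propoxy]dimethylsilane | CC(C)(C)[Si](C)(C)OCCCc1cc(OC)c2occc2c1 | intermediate
8 | 4-iodo-2-methoxyphenol | COc1cc(I)ccc1O | starting material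
9 | (4-iodo-2-methoxyphenoxy)triisopropylsilane | COc1cc(I)ccc1O[Si](C(C)C)(C(C)C)C(C)C | intermediate
10 | carbon monoxide | [C-]#[O+] | starting material
11 | methyl (2R,3S)-5-[3-(tert-butyldimethylsilyloxy)propyl]-7-methoxy-2-[3-methoxy-4-(triisopropylsilyloxy)phenyl]-2,3-dihydro-1-benzofuran-3-carboxylate (cis) | CC(C)(C)[Si](C)(C)OCCCc1cc(OC)c2c(c1)[C@H](C(=O)OC)[C@H](c1ccc(O[Si](C(C)C)(C(C)C)C(C)C)c(OC)c1)O2 | intermediate
12 | methyl (2R,3R)-5-[3-(tert-butyldimethylsilyloxy)propyl]-7-methoxy-2-[3-methoxy-4-(triisopropylsilyloxy)phenyl]-2,3-dihydro-1-benzofuran-3-carboxylate (trans) | CC(C)(C)[Si](C)(C)OCCCc1cc(OC)c2c(c1)[C@@H](C(=O)OC)[C@H](c1ccc(O[Si](C(C)C)(C(C)C)C(C)C)c(OC)c1)O2 | intermediate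
13 | {(2R,3S)-5-[3-(tert-butyldimethylsilyloxy)propyl]-7-methoxy-2-[3-methoxy-4-(triisopropylsilyloxy)phenyl]-2,3-dihydro-1-benzofuran-3-yl}methanol | CC(C)(C)[Si](C)(C)OCCCc1cc(OC)c2c(c1)[C@@H](CO)[C@H](c1ccc(O[Si](C(C)C)(C(C)C)C(C)C)c(OC)c1)O2 | intermediate
14 | (E)-p-coumaric acid | O=C(O)/C=C/c1ccc(O)cc1 | starting material
15 | triisopropylsilyl (E)-3-[4-(triisopropylsilyloxy)phenyl]acrylate | CC(C)[Si](OC(=O)/C=C/c1ccc(O[Si](C(C)C)(C(C)C)C(C)C)cc1)(C(C)C)C(C)C | intermediate
16 | (E)-3-[4-(triisopropylsilyloxy)phenyl]acrylic acid | O=C(O)/C=C/c1ccc(O[Si](C(C)C)(C(C)C)C(C)C)cc1 | intermediate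
17 | {(2R,3S)-5-[3-(tert-butyldimethylsilyloxy)propyl]-7-methoxy-2-[3-methoxy-4-(triisopropylsilyloxy)phenyl]-2,3-dihydro-1-benzofuran-3-yl}methyl (E)-3-[4-(triisopropylsilyloxy)phenyl]acrylate | CC(C)(C)[Si](C)(C)OCCCc1cc(OC)c2c(c1)[C@@H](COC(=O)/C=C/c1ccc(O[Si](C(C)C)(C(C)C)C(C)C)cc1)[C@H](c1ccc(O[Si](C(C)C)(C(C)C)C(C)C)c(OC)c1)O2 | intermediate
18 | {(2R,3S)-5-(3-hydroxypropyl)-7-methoxy-2-[3-methoxy-4-(triisopropylsilyloxy)phenyl]-2,3-dihydro-1-benzofuran-3-yl}methyl (E)-3-[4-(triisopropylsilyloxy)phenyl]acrylate | OCCCc1cc(OC)c2c(c1)[C@@H](COC(=O)/C=C/c1ccc(O[Si](C(C)C)(C(C)C)C(C)C)cc1)[C@H](c1ccc(O[Si](C(C)C)(C(C)C)C(C)C)c(OC)c1)O2 | intermediate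
19 | (E)-ferulic acid | COc1cc(/C=C/C(=O)O)ccc1O | starting material
20 | triisopropylsilyl (E)-3-[3-methoxy-4-(triisopropylsilyloxy)phenyl]acrylate | COc1cc(/C=C/C(=O)O[Si](C(C)C)(C(C)C)C(C)C)ccc1O[Si](C(C)C)(C(C)C)C(C)C | intermediate
21 | (E)-3-[3-methoxy-4-(triisopropylsilyloxy)phenyl]acrylic acid | COc1cc(/C=C/C(=O)O)ccc1O[Si](C(C)C)(C(C)C)C(C)C | intermediate
22 | tris-O-TIPS boehmenan X (2R,3S; all three phenols as TIPS ethers) | COc1cc(/C=C/C(=O)OCCCc2cc(OC)c3c(c2)[C@@H](COC(=O)/C=C/c2ccc(O[Si](C(C)C)(C(C)C)C(C)C)cc2)[C@H](c2ccc(O[Si](C(C)C)(C(C)C)C(C)C)c(OC)c2)O3)ccc1O[Si](C(C)C)(C(C)C)C(C)C | intermediate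
23 | (+)-boehmenan X (2R,3S) | COc1cc(/C=C/C(=O)OCCCc2cc(OC)c3c(c2)[C@@H](COC(=O)/C=C/c2ccc(O)cc2)[C@H](c2ccc(O)c(OC)c2)O3)ccc1O | target

## Step count and risks

Total step count: 13.
Longest linear sequence: 10 steps (1, 2, 3, 4, 6, 7, 9, 10, 12, 13). Steps 5, 8 and 11 are side branches.

**1. Step 6 (Proposed new method).**
- What may go wrong:
  - The aryl–Pd species is carbonylated and methanolysed before it can insert the weakly reactive furan double bond.
  - The C3–Pd intermediate rearomatises by base-assisted anti elimination, or opens the ring by β-aryloxide elimination.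
  - Silver(I) is reduced by CO.
  - Facial selectivity in the insertion is poor.
- Fallback approach: known chemistry, closing the ring instead of adding to a ring. It uses the enantioselective, cis-selective Rh(II)-carbene 1,5 C–H insertion of an aryldiazoacetate into a benzylic ether C–H bond.
- Route of the fallback: it sets out from 2 and 9 and comes back at 11, which is epimerised with DBU to 12 as in step 6.
- The primary alcohol of 2 is silylated in preference to the phenol, which is flanked by I and OMe (TBSCl 1.05 equiv, imidazole, CH2Cl2, 0 °C). This gives 4-[3-(tert-butyldimethylsilyloxy)propyl]-2-iodo-6-methoxyphenol F1.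
- Iodine–magnesium exchange on 9 (iPrMgCl·LiCl, THF, 0 °C) and trapping with paraformaldehyde gives [3-methoxy-4-(triisopropylsilyloxy)phenyl]methanol F2.
- Mitsunobu etherification of the two (PPh3, DIAD, THF) gives tert-butyl(3-{3-iodo-5-methoxy-4-[3-methoxy-4-(triisopropylsilyloxy)benzyloxy]phenyl}propoxy)dimethylsilane F3.
- Pd-catalysed coupling of its C–I bond with methyl diazoacetate (Pd(PPh3)4, Ag2CO3, Et3N, PhMe, rt) gives methyl 2-{5-[3-(tert-butyldimethylsilyloxy)propyl]-3-methoxy-2-[3-methoxy-4-(triisopropylsilyloxy)benzyloxy]phenyl}-2-diazoacetate F4.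
- A chiral dirhodium(II) carboxylate then closes the C2–C3 bond to give 11 (Rh2(S-PTTL)4 or its enantiomer, whichever gives 2R, PhMe, −60 °C).

**2. Step 2.**
- What may go wrong: the ring closure stalls at the alkynylphenol stage, the alkyne homocouples oxidatively, or the C–Si bond is partly cleaved and mixtures result.
- Fallback approach: the two furan carbons come from a masked acetaldehyde instead of an alkyne.
- Route of the fallback: it sets out from 2 and comes back at 6, replacing steps 2 and 3.
- Suzuki coupling of 2 with commercial (E)-2-(2-ethoxyvinyl)-4,4,5,5-tetramethyl-1,3,2-dioxaborolane (Pd(dppf)Cl2, K3PO4, dioxane–H2O, 80 °C) gives 2-[(E)-2-ethoxyvinyl]-4-(3-hydroxypropyl)-6-methoxyphenol F5.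
- Catalytic TsOH in THF then lets the phenol add to the protonated enol ether. Loss of ethanol aromatises the ring to 6.

**3. Step 10.**
- What may go wrong: the alkyl TBS ether is not fully discriminated from the silyl ether on the electron-poor coumarate phenol, or the coumarate ester undergoes acid-catalysed methanolysis during a slow deprotection.
- Fallback approach: the acylation order is inverted, and steric differentiation of two primary alcohols replaces protecting-group differentiation.
- Route of the fallback: it sets out from 13 and comes back at 22, bypassing 17 and 18.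
- The TBS ether of 13 is removed while no cinnamate is present (CSA, MeOH–CH2Cl2). This gives 3-{(2R,3S)-3-(hydroxymethyl)-7-methoxy-2-[3-methoxy-4-(triisopropylsilyloxy)phenyl]-2,3-dihydro-1-benzofuran-5-yl}propan-1-ol F6.
- The unhindered propanol is acylated ahead of the β-branched C9–OH with 21 (1.0 equiv, DCC, DMAP, CH2Cl2, −20 °C). This gives 3-{(2R,3S)-3-(hydroxymethyl)-7-methoxy-2-[3-methoxy-4-(triisopropylsilyloxy)phenyl]-2,3-dihydro-1-benzofuran-5-yl}propyl (E)-3-[3-methoxy-4-(triisopropylsilyloxy)phenyl]acrylate F7.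
- The remaining C9–OH is then esterified with 16 (DCC, DMAP) to give 22.

## Further compounds

F1 | step 6 | 4-[3-(tert-butyldimethylsilyloxy)propyl]-2-iodo-6-methoxyphenol | COc1cc(CCCO[Si](C)(C)C(C)(C)C)cc(I)c1O
F2 | step 6 | [3-methoxy-4-(triisopropylsilyloxy)phenyl]methanol | COc1cc(CO)ccc1O[Si](C(C)C)(C(C)C)C(C)C
F3 | step 6 | tert-butyl(3-{3-iodo-5-methoxy-4-[3-methoxy-4-(triisopropylsilyloxy)benzyloxy]phenyl}propoxy)dimethylsilane | COc1cc(CCCO[Si](C)(C)C(C)(C)C)cc(I)c1OCc1ccc(O[Si](C(C)C)(C(C)C)C(C)C)c(OC)c1
F4 | step 6 | methyl 2-{5-[3-(tert-butyldimethylsilyloxy)propyl]-3-methoxy-2-[3-methoxy-4-(triisopropylsilyloxy)benzyloxy]phenyl}-2-diazoacetate | COC(=O)C(=[N+]=[N-])c1cc(CCCO[Si](C)(C)C(C)(C)C)cc(OC)c1OCc1ccc(O[Si](C(C)C)(C(C)C)C(C)C)c(OC)c1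
F5 | step 2 | 2-[(E)-2-ethoxyvinyl]-4-(3-hydroxypropyl)-6-methoxyphenol | CCO/C=C/c1cc(CCCO)cc(OC)c1O
F6 | step 10 | 3-{(2R,3S)-3-(hydroxymethyl)-7-methoxy-2-[3-methoxy-4-(triisopropylsilyloxy)phenyl]-2,3-dihydro-1-benzofuran-5-yl}propan-1-ol | OCCCc1cc(OC)c2c(c1)[C@@H](CO)[C@H](c1ccc(O[Si](C(C)C)(C(C)C)C(C)C)c(OC)c1)O2
F7 | step 10 | 3-{(2R,3S)-3-(hydroxymethyl)-7-methoxy-2-[3-methoxy-4-(triisopropylsilyloxy)phenyl]-2,3-dihydro-1-benzofuran-5-yl}propyl (E)-3-[3-methoxy-4-(triisopropylsilyloxy)phenyl]acrylate | COc1cc(/C=C/C(=O)OCCCc2cc(OC)c3c(c2)[C@@H](CO)[C@H](c2ccc(O[Si](C(C)C)(C(C)C)C(C)C)c(OC)c2)O3)ccc1O[Si](C(C)C)(C(C)C)C(C)C
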